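## Retros

**Retrosynthetic overview**

1. The target is a pentan-2-ol chain with a 7-methoxy-2,2-dimethyl-2H-chromen-6-yl group on the carbinol carbon (R) and a 5-acetyl-6-hydroxybenzofuran-2-yl group on the methine carbon (S). The 2H-pyran ring is cut last, back to an aryl 2-methylbut-3-yn-2-yl ether of a bisphenol.
2. Enabling feature: the pyran ring O1–C2(CH3)2–C3=C4–C4a=C8a is the valence isomer of an ortho-quinone methide. O1 sits on C8a of ring A next to an unsubstituted C4a (para to the C7 methoxy) and C2 is quaternary, so a tertiary propargyl ether on O1 can be carried into the ring by a [3,3] shift, two hydrogen shifts and an oxa-6π closure.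
3. Furan ring: Sonogashira coupling and 5-endo-dig closure of a terminal alkyne with 1-(2,4-dihydroxy-5-iodophenyl)ethanone, which brings the acetyl and hydroxyl groups in unprotected.
4. Carbinol–CH2 bond and both stereocentres: lithiation–borylation of an (S)-benzylic carbamate (from a CBS reduction) with an (S)-β-methyl boronic ester from the chiral pool, then oxidation.
5. Ring order: both benzene rings are bought, the furan ring is closed in step 11, the pyran ring in step 13.

Key step: step 13

Remark: the given SMILES is read as R at the carbinol carbon and S at the methine carbon of the pentane chain, and all intermediates are drawn to match. Atom numbers in the text (O1, C2, C4a, C8, C8a) are those of the chromene in the target.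

## Route

Step 1
Reactants: 1 1-(4-hydroxy-2-methoxyphenyl)ethanone
Product: 2 1-[2-methoxy-4-(triisopropylsilyloxy)phenyl]ethanone
Conditions: i-Pr3SiCl, imidazole, DMF, 25 °C
Reagents that add atoms: chlorotriisopropylsilane, CC(C)[Si](Cl)(C(C)C)C(C)C
Why: Silyl ether formation on the acidic para-acyl phenol masks the only proton that would quench the organolithium of step 8; no stereocentre is involved.

Step 2
Reactants: 2 1-[2-methoxy-4-(triisopropylsilyloxy)phenyl]ethanone
Product: 3 (S)-1-[2-methoxy-4-(triisopropylsilyloxy)phenyl]ethanol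
Conditions: (R)-1-methyl-3,3-diphenyltetrahydro-1H,3H-pyrrolo[1,2-c][1,3,2]oxazaborole (10 mol %), BH3·SMe2, THF, −20 °C; MeOH quench
Reagents that add atoms: none
Why: CBS reduction: the (R)-oxazaborolidine–borane complex binds the ketone with the aryl group as the large substituent and delivers hydride to the Re face, which should set the (S)-carbinol.

Step 3
Reactants: 3 (S)-1-[2-methoxy-4-(triisopropylsilyloxy)phenyl]ethanol
Product: 4 (S)-1-[2-methoxy-4-(triisopropylsilyloxy)phenyl]ethyl N,N-diisopropylcarbamate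
Conditions: NaH, THF, 0 °C; i-Pr2NC(O)Cl, 0 → 50 °C
Reagents that add atoms: N,N-diisopropylcarbamoyl chloride, CC(C)N(C(C)C)C(Cl)=O
Why: O-Carbamoylation of the sodium alkoxide (acyl substitution at the carbamoyl chloride) installs the directing and leaving group for step 8 under basic conditions that do not touch the C–O stereocentre.

Step 4
Reactants: 5 (R)-3-bromo-2-methylpropan-1-ol
Product: 6 (S)-2-methyl-3-(4,4,5,5-tetramethyl-1,3,2-dioxaborolan-2-yl)propan-1-ol
Conditions: B2pin2, CuI (10 mol %), PPh3 (13 mol %), LiOMe, DMF, 25 °C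
Reagents that add atoms: bis(pinacolato)diboron, CC1(C)OB(OC1(C)C)B1OC(C)(C)C(C)(C)O1
Why: Copper-catalysed borylation of a primary alkyl bromide replaces bromine by the boryl group at a carbon that is not stereogenic, so the neighbouring centre is kept (the descriptor changes from R to S only through the priority switch).

Step 5
Reactants: 6 (S)-2-methyl-3-(4,4,5,5-tetramethyl-1,3,2-dioxaborolan-2-yl)propan-1-ol
Product: 7 (S)-2-methyl-3-(4,4,5,5-tetramethyl-1,3,2-dioxaborolan-2-yl)propanal
Conditions: Dess–Martin periodinane, CH2Cl2, 0 → 25 °C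
Reagents that add atoms: none
Why: Dess–Martin oxidation of the primary alcohol to the aldehyde runs without base, so the C–B bond and the α-methyl stereocentre should stay intact.

Step 6
Reactants: 7 (S)-2-methyl-3-(4,4,5,5-tetramethyl-1,3,2-dioxaborolan-2-yl)propanal
Product: 8 (S)-4,4,5,5-tetramethyl-2-(2-methylbut-3-yn-1-yl)-1,3,2-dioxaborolane
Conditions: dimethyl (1-diazo-2-oxopropyl)phosphonate, K2CO3, MeOH, 0 °C
Reagents that add atoms: dimethyl (1-diazo-2-oxopropyl)phosphonate, COP(=O)(OC)C(=[N+]=[N-])C(C)=O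
Why: Seyferth–Gilbert homologation with the Ohira–Bestmann reagent (alkylidene carbene, 1,2-hydrogen shift) turns the aldehyde into the terminal alkyne at 0 °C, mild enough to keep the α-stereocentre.

Step 7
Reactants: 8 (S)-4,4,5,5-tetramethyl-2-(2-methylbut-3-yn-1-yl)-1,3,2-dioxaborolane
Product: 9 (S)-trimethyl[3-methyl-4-(4,4,5,5-tetramethyl-1,3,2-dioxaborolan-2-yl)but-1-yn-1-yl]silane
Conditions: Me3SiOTf, Et3N, Zn(OTf)2 (10 mol %), CH2Cl2, 25 °C
Reagents that add atoms: trimethylsilyl trifluoromethanesulfonate, C[Si](C)(C)OS(=O)(=O)C(F)(F)F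
Why: Zinc-acetylide-mediated C-silylation of the terminal alkyne removes the acidic proton without a strong base, which the boronic ester would not tolerate; the stereocentre is not involved.

Step 8
Reactants: 4 (S)-1-[2-methoxy-4-(triisopropylsilyloxy)phenyl]ethyl N,N-diisopropylcarbamate; 9 (S)-trimethyl[3-methyl-4-(4,4,5,5-tetramethyl-1,3,2-dioxaborolan-2-yl)but-1-yn-1-yl]silane
Product: 13 (2R,4S)-2-[2-methoxy-4-(triisopropylsilyloxy)phenyl]-4-methyl-6-(trimethylsilyl)hex-5-yn-2-ol, via lithiated carbamate 10 (not isolated), via boronate complex 11 (not isolated), via tertiary boronic ester 12 (not isolated)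
Conditions: 4, s-BuLi, Et2O, −78 °C; 9, −78 °C; MgBr2·OEt2, MeOH, −78 → 25 °C; then NaOH, H2O2, THF/H2O, 0 °C
Reagents that add atoms: hydrogen peroxide, OO
Why: Lithiation–borylation: s-BuLi removes the benzylic proton with retention to give the configurationally stable 10, which takes up 9 with retention to give 11; the stereospecific 1,2-metallate rearrangement anti to the carbamate (driven by MgBr2/MeOH for the electron-rich arene) gives 12, and oxidation with retention should set the (R)-carbinol, while the (S)-methine is carried in unchanged from 9.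

Step 9
Reactants: 13 (2R,4S)-2-[2-methoxy-4-(triisopropylsilyloxy)phenyl]-4-methyl-6-(trimethylsilyl)hex-5-yn-2-ol
Product: 14 (2R,4S)-2-(4-hydroxy-2-methoxyphenyl)-4-methylhex-5-yn-2-ol
Conditions: Bu4NF, THF, 0 → 25 °C
Reagents that add atoms: none
Why: Fluoride-induced desilylation cleaves the aryl silyl ether and the alkynylsilane in one operation under basic conditions that spare the acid-labile tertiary benzylic alcohol.

Step 10
Reactants: 15 1-(2,4-dihydroxyphenyl)ethanone
Product: 16 1-(2,4-dihydroxy-5-iodophenyl)ethanone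
Conditions: ICl, AcOH, 25 °C
Reagents that add atoms: iodine monochloride, ClI
Why: Electrophilic aromatic iodination should go to C5, para to the chelated 2-hydroxyl and ortho to the free 4-hydroxyl, the less hindered of the two activated positions.

Step 11
Reactants: 14 (2R,4S)-2-(4-hydroxy-2-methoxyphenyl)-4-methylhex-5-yn-2-ol; 16 1-(2,4-dihydroxy-5-iodophenyl)ethanone
Product: 18 1-{6-hydroxy-2-[(2S,4R)-4-hydroxy-4-(4-hydroxy-2-methoxyphenyl)pentan-2-yl]-1-benzofuran-5-yl}ethanone, via alkynylphenol 17 (not isolated)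
Conditions: PdCl2(PPh3)2 (5 mol %), CuI (10 mol %), Et3N, DMF, 25 → 60 °C
Reagents that add atoms: none
Why: Sonogashira coupling gives 17, whose hydroxyl ortho to the alkyne (acidified by the para acetyl group) adds 5-endo-dig to close the furan ring (heteroannulation); the acetyl and the chelated hydroxyl need no protection and neither stereocentre is touched.

Step 12
Reactants: 18 1-{6-hydroxy-2-[(2S,4R)-4-hydroxy-4-(4-hydroxy-2-methoxyphenyl)pentan-2-yl]-1-benzofuran-5-yl}ethanone; 19 3-chloro-3-methylbut-1-yne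
Product: 20 1-{6-hydroxy-2-[(2S,4R)-4-hydroxy-4-{2-methoxy-4-[(2-methylbut-3-yn-2-yl)oxy]phenyl}pentan-2-yl]-1-benzofuran-5-yl}ethanone
Conditions: 19, DBU, CuCl2 (1 mol %), MeCN, 0 °C
Reagents that add atoms: none
Why: Copper-catalysed O-propargylation of a phenoxide with a tertiary propargylic chloride should select the ring A hydroxyl, because the hydrogen-bonded hydroxyl ortho to the acetyl group and the tertiary alcohol are far weaker nucleophiles, and 0 °C avoids loss of water from the para-hydroxybenzylic carbinol.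

Step 13
Reactants: 20 1-{6-hydroxy-2-[(2S,4R)-4-hydroxy-4-{2-methoxy-4-[(2-methylbut-3-yn-2-yl)oxy]phenyl}pentan-2-yl]-1-benzofuran-5-yl}ethanone
Product: 24 1-{6-hydroxy-2-[(2S,4R)-4-hydroxy-4-(7-methoxy-2,2-dimethyl-2H-chromen-6-yl)pentan-2-yl]-1-benzofuran-5-yl}ethanone (CNP0233723.2), via allenyl dienone 21 (not isolated), via allenylphenol 22 (not isolated), via ortho-quinone methide 23 (not isolated)
Conditions: PhNEt2, o-xylene, 140 °C, sealed tube under argon
Reagents that add atoms: none
Why: Heating the aryl 2-methylbut-3-yn-2-yl ether starts an aromatic propargyl Claisen rearrangement ([3,3]-sigmatropic shift) to C4a that gives allenyl dienone 21, which tautomerises to ortho-allenylphenol 22, and a [1,5]-hydrogen shift from the phenolic oxygen to the central allene carbon then gives the (Z)-configured ortho-quinone methide 23. The closest known reaction type is the thermal conversion of aryl 1,1-dimethylpropargyl ethers into 2,2-dimethyl-2H-chromenes. The pyran ring is closed by a thermal, disrotatory oxa-6π electrocyclisation of 23 that forms the O1–C2 bond and restores the aromaticity of ring A. No stereocentre is formed, and the two existing ones are remote from the reacting atoms and should not be touched. The step needs regioselectivity between the two ortho carbons and survival of the tertiary benzylic carbinol: C8 lies between the ether oxygen and the methoxy group, whose methyl is pushed over it by the neighbouring carbinol, so the shift should go to C4a, and the weakly basic medium together with the etherified para oxygen should keep the carbinol from ionising or forming a para-quinone methide. The quaternary C2 carries no hydrogen that could divert the cascade, and the chelated hydroxyl on the benzofuran bears no propargyl group and takes no part.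

## Compound list

1 | 1-(4-hydroxy-2-methoxyphenyl)ethanone | CC(=O)c1ccc(O)cc1OC | starting material
2 | 1-[2-methoxy-4-(triisopropylsilyloxy)phenyl]ethanone | CC(=O)c1ccc(O[Si](C(C)C)(C(C)C)C(C)C)cc1OC | intermediate
3 | (S)-1-[2-methoxy-4-(triisopropylsilyloxy)phenyl]ethanol | COc1cc(O[Si](C(C)C)(C(C)C)C(C)C)ccc1[C@H](C)O | intermediate
4 | (S)-1-[2-methoxy-4-(triisopropylsilyloxy)phenyl]ethyl N,N-diisopropylcarbamate | COc1cc(O[Si](C(C)C)(C(C)C)C(C)C)ccc1[C@H](C)OC(=O)N(C(C)C)C(C)C | intermediate
5 | (R)-3-bromo-2-methylpropan-1-ol | OC[C@@H](C)CBr | starting material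
6 | (S)-2-methyl-3-(4,4,5,5-tetramethyl-1,3,2-dioxaborolan-2-yl)propan-1-ol | OC[C@@H](C)CB1OC(C)(C)C(C)(C)O1 | intermediate
7 | (S)-2-methyl-3-(4,4,5,5-tetramethyl-1,3,2-dioxaborolan-2-yl)propanal | O=C[C@@H](C)CB1OC(C)(C)C(C)(C)O1 | intermediate
8 | (S)-4,4,5,5-tetramethyl-2-(2-methylbut-3-yn-1-yl)-1,3,2-dioxaborolane | C#C[C@@H](C)CB1OC(C)(C)C(C)(C)O1 | intermediate
9 | (S)-trimethyl[3-methyl-4-(4,4,5,5-tetramethyl-1,3,2-dioxaborolan-2-yl)but-1-yn-1-yl]silane | C[Si](C)(C)C#C[C@@H](C)CB1OC(C)(C)C(C)(C)O1 | intermediate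
10 | (S)-1-lithio-1-[2-methoxy-4-(triisopropylsilyloxy)phenyl]ethyl N,N-diisopropylcarbamate (lithium in the place of the benzylic hydrogen of 4) | COc1cc(O[Si](C(C)C)(C(C)C)C(C)C)ccc1[C@]([Li])(C)OC(=O)N(C(C)C)C(C)C | intermediate
11 | lithium boronate complex of 10 and 9 (boron in the place of lithium, carbamate still on carbon) | [Li+].COc1cc(O[Si](C(C)C)(C(C)C)C(C)C)ccc1[C@](C)(OC(=O)N(C(C)C)C(C)C)[B-]1(C[C@H](C)C#C[Si](C)(C)C)OC(C)(C)C(C)(C)O1 | intermediate
12 | 2-{(2S,4S)-2-[2-methoxy-4-(triisopropylsilyloxy)phenyl]-4-methyl-6-(trimethylsilyl)hex-5-yn-2-yl}-4,4,5,5-tetramethyl-1,3,2-dioxaborolane (boron where the hydroxyl of 13 will stand) | COc1cc(O[Si](C(C)C)(C(C)C)C(C)C)ccc1[C@](C)(B1OC(C)(C)C(C)(C)O1)C[C@H](C)C#C[Si](C)(C)C | intermediate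
13 | (2R,4S)-2-[2-methoxy-4-(triisopropylsilyloxy)phenyl]-4-methyl-6-(trimethylsilyl)hex-5-yn-2-ol | COc1cc(O[Si](C(C)C)(C(C)C)C(C)C)ccc1[C@](C)(O)C[C@H](C)C#C[Si](C)(C)C | intermediate
14 | (2R,4S)-2-(4-hydroxy-2-methoxyphenyl)-4-methylhex-5-yn-2-ol | COc1cc(O)ccc1[C@](C)(O)C[C@H](C)C#C | intermediate
15 | 1-(2,4-dihydroxyphenyl)ethanone | CC(=O)c1ccc(O)cc1O | starting material
16 | 1-(2,4-dihydroxy-5-iodophenyl)ethanone | CC(=O)c1cc(I)c(O)cc1O | intermediate
17 | 1-{2,4-dihydroxy-5-[(3S,5R)-5-hydroxy-5-(4-hydroxy-2-methoxyphenyl)-3-methylhex-1-yn-1-yl]phenyl}ethanone | COc1cc(O)ccc1[C@](C)(O)C[C@H](C)C#Cc1cc(C(C)=O)c(O)cc1O | intermediate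
18 | 1-{6-hydroxy-2-[(2S,4R)-4-hydroxy-4-(4-hydroxy-2-methoxyphenyl)pentan-2-yl]-1-benzofuran-5-yl}ethanone | COc1cc(O)ccc1[C@](C)(O)C[C@H](C)c1cc2cc(C(C)=O)c(O)cc2o1 | intermediate
19 | 3-chloro-3-methylbut-1-yne | CC(C)(Cl)C#C | starting material
20 | 1-{6-hydroxy-2-[(2S,4R)-4-hydroxy-4-{2-methoxy-4-[(2-methylbut-3-yn-2-yl)oxy]phenyl}pentan-2-yl]-1-benzofuran-5-yl}ethanone | COc1cc(OC(C)(C)C#C)ccc1[C@](C)(O)C[C@H](C)c1cc2cc(C(C)=O)c(O)cc2o1 | intermediate
21 | 1-{6-hydroxy-2-[(2S,4R)-4-hydroxy-4-[6-methoxy-3-(3-methylbuta-1,2-dien-1-yl)-4-oxocyclohexa-1,5-dien-1-yl]pentan-2-yl]-1-benzofuran-5-yl}ethanone (both configurations at the ring sp3 carbon) | COC1=CC(=O)C(C=C=C(C)C)C=C1[C@](C)(O)C[C@H](C)c1cc2cc(C(C)=O)c(O)cc2o1 | intermediate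
22 | 1-{6-hydroxy-2-[(2S,4R)-4-hydroxy-4-[4-hydroxy-2-methoxy-5-(3-methylbuta-1,2-dien-1-yl)phenyl]pentan-2-yl]-1-benzofuran-5-yl}ethanone | COc1cc(O)c(C=C=C(C)C)cc1[C@](C)(O)C[C@H](C)c1cc2cc(C(C)=O)c(O)cc2o1 | intermediate
23 | 1-{6-hydroxy-2-[(2S,4R)-4-hydroxy-4-[(3Z)-6-methoxy-3-(3-methylbut-2-en-1-ylidene)-4-oxocyclohexa-1,5-dien-1-yl]pentan-2-yl]-1-benzofuran-5-yl}ethanone | CC(C)=C/C=C1/C=C([C@](C)(O)C[C@H](C)c2cc3cc(C(C)=O)c(O)cc3o2)C(OC)=CC1=O | intermediate
24 | 1-{6-hydroxy-2-[(2S,4R)-4-hydroxy-4-(7-methoxy-2,2-dimethyl-2H-chromen-6-yl)pentan-2-yl]-1-benzofuran-5-yl}ethanone (CNP0233723.2) | COc1cc2c(cc1[C@](C)(O)C[C@H](C)c1cc3cc(C(C)=O)c(O)cc3o1)C=CC(C)(C)O2 | target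

## Step count and risks

Total step count: 13.
Longest linear sequence: 9 steps (steps 4, 5, 6, 7, 8, 9, 11, 12 and 13; 5 → 6 → 7 → 8 → 9 → 13 → 14 → 18 → 20 → 24).

Steps most likely to fail:

**Step 8.** The boronate complex of the electron-rich, ortho-substituted benzylic carbamate may revert to its components or ionise before the 1,2-shift, giving low conversion or erosion of configuration at the carbinol carbon; lithiation of the ring next to the methoxy group may also compete. The fallback sets out from ketone 2 and boronic ester 9 and comes back at 13. Boronic ester 9 is activated as its aryl boronate complex (3,5-bis(trifluoromethyl)phenyllithium, THF, −78 °C) and cleaved with I2 to (R)-(4-iodo-3-methylbut-1-yn-1-yl)trimethylsilane F1. Iodine–lithium exchange (t-BuLi, Et2O, −78 °C) gives (S)-[2-methyl-4-(trimethylsilyl)but-3-yn-1-yl]lithium F2, which is added to ketone 2 at −78 °C. This addition has no facial control and should give 13 together with (2S,4S)-2-[2-methoxy-4-(triisopropylsilyloxy)phenyl]-4-methyl-6-(trimethylsilyl)hex-5-yn-2-ol F3. Because the methine centre is already fixed, the two are diastereomers and are separated by chromatography.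

**Step 13.** At 140 °C the tertiary benzylic carbinol may lose water, or the sigmatropic shift may go to the hindered carbon between the two oxygens. The fallback sets out from bisphenol 18 and comes back at 24 without any compound outside the list. Bisphenol 18 is heated with 3-methylbut-2-enal in pyridine at 110 °C. Aldol-type C-alkylation at C4a by the enal, loss of water to the same ortho-quinone methide and oxa-6π closure build the pyran ring directly. The chelated hydroxyl of the benzofuran is not expected to take part.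

**Step 4.** Deprotonation of the free hydroxyl by LiOMe may lead to intramolecular displacement of bromide or to exchange at boron, so that little of the boronic ester is obtained. The fallback sets out from 5 and comes back at 6. The hydroxyl is masked first (t-BuMe2SiCl, imidazole, DMF) to give (R)-(3-bromo-2-methylpropoxy)(tert-butyl)dimethylsilane F4. The same copper-catalysed borylation (B2pin2, CuI, PPh3, LiOMe, DMF) then gives (S)-tert-butyldimethyl[2-methyl-3-(4,4,5,5-tetramethyl-1,3,2-dioxaborolan-2-yl)propoxy]silane F5. HCl in MeOH at 0 °C removes the silyl group and leaves the boronic ester.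

## Further compounds

F1 | step 8 | (R)-(4-iodo-3-methylbut-1-yn-1-yl)trimethylsilane | C[Si](C)(C)C#C[C@@H](C)CI
F2 | step 8 | (S)-[2-methyl-4-(trimethylsilyl)but-3-yn-1-yl]lithium | C[Si](C)(C)C#C[C@@H](C)C[Li]
F3 | step 8 | (2S,4S)-2-[2-methoxy-4-(triisopropylsilyloxy)phenyl]-4-methyl-6-(trimethylsilyl)hex-5-yn-2-ol | COc1cc(O[Si](C(C)C)(C(C)C)C(C)C)ccc1[C@@](C)(O)C[C@H](C)C#C[Si](C)(C)C
F0 | step 13 | none | none
F4 | step 4 | (R)-(3-bromo-2-methylpropoxy)(tert-butyl)dimethylsilane | CC(C)(C)[Si](C)(C)OC[C@@H](C)CBr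
F5 | step 4 | (S)-tert-butyldimethyl[2-methyl-3-(4,4,5,5-tetramethyl-1,3,2-dioxaborolan-2-yl)propoxy]silane | CC(C)(C)[Si](C)(C)OC[C@@H](C)CB1OC(C)(C)C(C)(C)O1
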